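## The problem

Target 20 is a depside without stereocentres: a 2,4-dihydroxy-6-methylbenzoyl unit (ring A, C1'–C6', ester carbonyl C7' on C1') is esterified with the C4 hydroxyl of 2-heptyl-4,6-dihydroxybenzoic acid (ring B, C1–C6, carboxyl on C1, heptyl on C2). The central bond O(C4)–C7' is the hard one: C7' sits between the C2' hydroxyl and the C6' methyl, so the acid is doubly ortho-hindered, and the nucleophile is an electron-poor phenol para to a carboxyl group. The molecule has four acidic O–H groups (three phenols and a carboxylic acid) and only one phenol may be acylated; the usual answer protects all the others and turns a two-ring problem into a protecting-group exercise. Both rings carry the 1-carboxy-2,4-dioxy-6-alkyl pattern, in which the alkyl group (methyl on C6', heptyl on C2) is meta to both oxygens and ortho to the carboxyl carbon, a position that substitution chemistry on a resorcinol reaches poorly. The finished compound is fragile: the free salicylic acid of ring B loses carbon dioxide on heating or in acid, and the aryl ester is cleaved or exchanged by hydroxide, alkoxides and amines, so the last step must be neutral and mild. The feature that opens a way is the atom sequence of ring A: C7'(=O)–C1'–C2'(O)–C3'–C4'(O)–C5'–C6'–CH3 is an eight-carbon chain with oxygen on every second carbon, closed by the single ring bond C1'–C6'. Ring A is therefore a folded 3,5,7-trioxooctanoyl group whose ester carbon C7' is C1 of the chain, and C1 can be an unhindered ketene carbon before the ring exists. Ring B has the same sequence with heptyl in place of methyl, so its chain is the ring A chain lengthened by six carbons at the methyl end, and one construction can serve both rings.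

## Retrosynthesis

**20 ⇒ 19.** The benzyl–oxygen bond of the ring B carboxyl is cut. Hydrogenolysis is neutral and runs at room temperature, which suits both the decarboxylation-prone acid and the depside ester. A methyl ester or a ketal on ring B would need a nucleophile or hydroxide for removal, which the depside would not survive. The benzyl ester is the only protecting group of the route.

**19 ⇒ 7 + 15.** Two bonds are cut together: the ester bond O(C4)–C7' and the ring bond C1'–C6'. Cutting only the ester bond leaves a hindered acid that needs two phenol protecting groups. Cutting both removes ring A altogether. The precursor 7 is an acyclic C8 chain masked as a dioxinone, with no aromatic ring and no protecting group. In the forward direction, cycloreversion of the dioxinone ring of 7 gives acylketene 16, the C4 hydroxyl of 15 adds to it to give aryl triketo ester 17, and aldol closure through 18 with dehydration builds ring A around the ester that already exists. The forward reaction must capture the ketene at the C4 hydroxyl and not at the chelated C6 hydroxyl of 15, and must do so faster than the ketene cyclises onto its own enol. The ring closure of 17 must go to the ketone and not to the aryl ester carbon.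

**15 ⇒ 10 + 11.** The same pair of cuts is made on ring B: the ester bond to the benzyl oxygen and the ring bond C1–C2. Thermolysis of 10 gives acylketene 12, benzyl alcohol 11 traps it to give 13, and aldol closure through 14 gives the arene. The heptyl group is placed by the order of atoms in the chain, so there is no regiochemical question of the kind that carboxylation of a 5-alkylresorcinol would raise. No free, decarboxylation-prone resorcylic acid is handled. The step also rehearses the key step with an ordinary alcohol as the trap.

**10 ⇒ 7 + 8.** The bond between C5 and C6 of the undecyl chain of 10 is cut, that is, between the methyl carbon of 7 and C1 of a hexyl group. Trianion 9 of 7 is alkylated at its terminal carbon by 1-iodohexane 8. The neighbouring cut, between C4 and C5 (an octanoyl donor onto dianion 6 of 4), would need a second acylation sequence in parallel and a separately prepared acyl donor. The chosen cut starts from 7, which ring A needs anyway, and from a purchased iodide, so one batch of one intermediate serves both rings. The precursor is shorter by six carbons. The forward reaction requires the third deprotonation to take place at the methyl group and alkylation at that carbon only, and the polyanion must not cyclise.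

**7 ⇒ 4 + 5.** The bond between the terminal ketone carbon C4 of the pentyl chain and the adjacent methylene C3 is cut. Dianion 6 of keto-dioxinone 4 is acylated at its terminal carbon by N-methoxy-N-methylacetamide 5, a purchased reagent. The forward reaction requires acylation at the terminal carbon of the dianion, and the product must not meet base.

**4 ⇒ 1 + 2.** The bond between the acetyl carbon and the C6 methyl carbon of the dioxinone is cut. Dienolate 3 of commercial 1 is acylated at its γ-carbon by acetyl chloride 2. Both components are bulk chemicals.

## Roads not taken

Alternative 1: Cut only the ester bond O(C4)–C7'. This is the obvious route. Purchased orsellinic acid A1 would be perbenzylated and the benzyl ester saponified to give 2,4-bis(benzyloxy)-6-methylbenzoic acid A2. A2, activated as a mixed anhydride or acid chloride, would acylate the C4 hydroxyl of 15 to give the tribenzyl depside A3, and threefold hydrogenolysis would give 20.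
- In A2 the carbonyl carbon lies between a benzyloxy group and a methyl group, so the acylation must be forced through a very electrophilic acyl species, which also opens C-acylation of the electron-rich ring of 15.
- Ring A needs two protecting groups and two to three steps only to hide phenols that, in the chosen plan, do not yet exist when the ester is made.
- No ring is built, and the step count is no lower.

Alternative 2: Cut the ester bond and the ring A bonds C1'–C2' and C5'–C6'. The C4 hydroxyl of 15 would be acylated with an unhindered but-2-ynoyl group to give ynoate A4. A Diels–Alder reaction of A4 with 1-methoxy-1,3-bis(trimethylsilyloxy)buta-1,3-diene A5, followed by loss of the C1 methoxy group and desilylation, would give 19.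
- This also makes the ester before the ring, but A4 is a β-methyl ynoate, a sluggish dienophile that needs prolonged heating.
- A5 is a ketene acetal nucleophilic enough to attack the activated aryl ester carbonyl of A4 (acyl transfer with loss of 15) and to silylate its free C6 hydroxyl.
- Regiochemistry rests on the polarisation of both partners, whereas in the chosen plan it is fixed by the order of atoms in one chain.
- A5 needs its own two-step preparation and shares nothing with ring B, whereas 7 serves both rings.

Alternative 3: Cut only the ester bond, but form it from a ketene with ring A already in place. This is the order of the biosynthesis, in which the finished aromatic acyl group is handed to the phenol. A1 would be converted into the ketal 7-hydroxy-5-methyl-2,2-diphenyl-4H-1,3-benzodioxin-4-one A6. Irradiation would expel the ketal carbon and give quinoketene A7, to be captured by the C4 hydroxyl of 15 to give 19.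
- A7 is captured by any phenol present. The C7 hydroxyl of a second molecule of A6 and the ring A hydroxyls of 19 compete with 15, which leads to oligomeric depsides unless ring A is protected again.
- The aryl benzoate product absorbs in the same region as A6 and is open to photo-Fries rearrangement.
- Ring A must exist first, so nothing is constructed, and ring B still needs its own route.
- In the chosen plan the ring A oxygens are still ketone or enol oxygens while the ketene is present, so the only phenols competing for it are those of 15.

Key step: step 5

Assumption: all 1,3-dicarbonyl compounds are written as keto tautomers although they exist largely as enols; 14 and 18 form as mixtures of stereoisomers whose stereocentres vanish on aromatisation, and the target has none.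

## Steps

Step 1
Reactants: 1 2,2,6-trimethyl-4H-1,3-dioxin-4-one; 2 acetyl chloride
Product: 4 2,2-dimethyl-6-(2-oxopropyl)-4H-1,3-dioxin-4-one, via lithium dienolate 3 (not isolated)
Conditions: 1 (2 equiv), LiN(SiMe3)2 (2 equiv), THF, −78 °C; then 2 (1 equiv), −78 °C; 1 M HCl
Reagents that add atoms: none
Why: Kinetic deprotonation of the C6 methyl group gives the extended dienolate 3, which the acid chloride acylates at the terminal (γ) carbon, a vinylogous Claisen acylation well established for this dioxinone. Two equivalents of enolate are used because 4 is more acidic than 1 and quenches one of them.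

Step 2
Reactants: 4 2,2-dimethyl-6-(2-oxopropyl)-4H-1,3-dioxin-4-one; 5 N-methoxy-N-methylacetamide
Product: 7 6-(2,4-dioxopentyl)-2,2-dimethyl-4H-1,3-dioxin-4-one, via dilithium dianion 6 (not isolated)
Conditions: LiN(iPr)2 (2.2 equiv), THF, −78 °C; then 5, −78 → −40 °C; 1 M HCl, 0 °C
Reagents that add atoms: none
Why: The first deprotonation removes the doubly activated methylene proton and the second a terminal methyl proton, and dianion 6 reacts at its more basic terminal carbon (Claisen-type acylation of a 1,3-dicarbonyl dianion, established for this keto-dioxinone). The chelated tetrahedral adduct of the N-methoxy-N-methyl amide collapses only on acidic work-up, so the base-sensitive product never meets the enolate; 7 is made on a scale that covers steps 3 and 5 and is used without chromatography because it cyclises on silica.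

Step 3
Reactants: 7 6-(2,4-dioxopentyl)-2,2-dimethyl-4H-1,3-dioxin-4-one; 8 1-iodohexane
Product: 10 6-(2,4-dioxoundecyl)-2,2-dimethyl-4H-1,3-dioxin-4-one, via trilithium trianion 9 (not isolated)
Conditions: LiN(iPr)2 (3.3 equiv), THF, −78 → −20 °C; then 8 (1.1 equiv), −78 → 0 °C; 1 M HCl, 0 °C
Reagents that add atoms: none
Why: Three equivalents of amide base remove a proton from each of the two doubly activated methylene groups and then from the terminal methyl group, and trianion 9 reacts with the primary iodide at this last-formed, most basic carbon (terminal C-alkylation of a polycarbonyl polyanion, as known for dianions of 1,3-diketones and trianions of 1,3,5-triketones and 3,5-dioxo esters). In 9 every ketone is an enolate, so the aldol cyclisation that consumes 7 under weak base has no electrophile; the product dianion is less basic than 9, which limits a second alkylation, and cold acid work-up gives 10, used crude.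

Step 4
Reactants: 10 6-(2,4-dioxoundecyl)-2,2-dimethyl-4H-1,3-dioxin-4-one; 11 benzyl alcohol
Product: 15 benzyl 2-heptyl-4,6-dihydroxybenzoate, via acylketene 12 (not isolated), via benzyl triketo ester 13 (not isolated), via aldol adduct 14 (not isolated)
Conditions: 11 (1.5 equiv), PhMe, 110 °C; then Cs2CO3, iPrOH/CH2Cl2, rt; then HCl in iPrOH, rt
Reagents that add atoms: none
Why: Retro-[4+2] loss of acetone from 10 gives acylketene 12, which the alcohol captures to give 13; carbonate then triggers the 6-(enolendo)-exo-trig aldol of C2 onto the heptyl ketone C7, and acid completes dehydration of 14 to the arene (dioxinone thermolysis, ketene capture and triketo ester aromatisation, established for alkyl resorcylates). The heptyl group is ortho to the ester by construction, and the hindered alcohol co-solvent avoids ester exchange.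

Step 5
Reactants: 7 6-(2,4-dioxopentyl)-2,2-dimethyl-4H-1,3-dioxin-4-one; 15 benzyl 2-heptyl-4,6-dihydroxybenzoate
Product: 19 benzyl 4-[(2,4-dihydroxy-6-methylbenzoyl)oxy]-2-heptyl-6-hydroxybenzoate, via acylketene 16 (not isolated), via aryl triketo ester 17 (not isolated), via aldol adduct 18 (not isolated)
Conditions: 15 (1.2 equiv), PhMe, 110 °C, slow addition of 7; then Et3N, CH2Cl2, 0 °C → rt; then CF3CO2H, rt
Reagents that add atoms: none
Why: Key step; chain atoms of 16 and 17 are numbered C1 (ketene and later ester carbon, the future C7') to C8 (methyl). Heating 7 causes retro-[4+2] loss of acetone and releases acylketene 16, whose sp carbon has no ortho substituents and adds an O–H bond through a six-membered hydrogen-bonded transition state; this is the dioxinone thermolysis with O–H capture that gives β-keto esters and, from diketo-dioxinones and alcohols, resorcylate esters, here applied with a phenol as the O–H partner. Of the two hydroxyls of 15 the one at C4 should react, because the C6 hydroxyl is locked in a hydrogen bond to the benzyl ester carbonyl and is the poorer nucleophile and proton donor, the same preference that governs acylation of 2,4-dihydroxybenzoates in general. Ring A has no phenols yet, since its oxygens are still ketone or enol oxygens, and a concentrated solution of excess 15 with slow generation of 16 favours the bimolecular capture over cyclisation of the ketene onto its own C5 enol oxygen. In the second operation Et3N enolises the β-keto ester of 17 and C2 adds to the methyl ketone C7, a 6-(enolendo)-exo-trig aldol closure that forms the C1'–C6' bond and gives 18; acid then removes water and the dione enolises, so the ring becomes aromatic irreversibly. The two stereocentres of 18 form without control and are both erased on aromatisation. The closure must take place at the ketone C7 and not at the aryl ester carbon C1 (lactonisation by the C5 enol oxygen or Claisen closure from C6, each with loss of 15): the methyl ketone is more electrophilic than an ester carbonyl enolised toward C2, and a weak amine base in an aprotic, alcohol-free medium avoids alkoxide exchange and the chelated metal enolates that favour the Claisen mode. Once ring A is aromatic the ester is a di-ortho-substituted aryl benzoate that no longer exchanges.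

Step 6
Reactants: 19 benzyl 4-[(2,4-dihydroxy-6-methylbenzoyl)oxy]-2-heptyl-6-hydroxybenzoate
Product: 20 4-[(2,4-dihydroxy-6-methylbenzoyl)oxy]-2-heptyl-6-hydroxybenzoic acid
Conditions: H2 (1 atm), Pd/C, EtOAc, rt
Reagents that add atoms: none
Why: Hydrogenolysis of the benzylic C–O bond frees the carboxylic acid under neutral conditions that leave the aryl ester and the arenes untouched. The product is isolated by filtration and evaporation below room temperature to avoid decarboxylation.

## Compound list

1 | 2,2,6-trimethyl-4H-1,3-dioxin-4-one | CC1=CC(=O)OC(C)(C)O1 | starting material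
2 | acetyl chloride | CC(=O)Cl | starting material
3 | lithium 2,2-dimethyl-6-methylidene-6H-1,3-dioxin-4-olate (lithium dienolate of 1) | [Li+].C=C1C=C([O-])OC(C)(C)O1 | intermediate
4 | 2,2-dimethyl-6-(2-oxopropyl)-4H-1,3-dioxin-4-one | CC(=O)CC1=CC(=O)OC(C)(C)O1 | intermediate
5 | N-methoxy-N-methylacetamide | CC(=O)N(C)OC | starting material
6 | dilithium 2,2-dimethyl-6-(2-oxidoprop-2-en-1-ylidene)-6H-1,3-dioxin-4-olate (dianion of 4) | [Li+].[Li+].C=C([O-])C=C1C=C([O-])OC(C)(C)O1 | intermediate
7 | 6-(2,4-dioxopentyl)-2,2-dimethyl-4H-1,3-dioxin-4-one | CC(=O)CC(=O)CC1=CC(=O)OC(C)(C)O1 | intermediate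
8 | 1-iodohexane | CCCCCCI | starting material
9 | trilithium 6-(2,4-dioxidopenta-2,4-dien-1-ylidene)-2,2-dimethyl-6H-1,3-dioxin-4-olate (trianion of 7) | [Li+].[Li+].[Li+].C=C([O-])C=C([O-])C=C1C=C([O-])OC(C)(C)O1 | intermediate
10 | 6-(2,4-dioxoundecyl)-2,2-dimethyl-4H-1,3-dioxin-4-one | CCCCCCCC(=O)CC(=O)CC1=CC(=O)OC(C)(C)O1 | intermediate
11 | benzyl alcohol | OCc1ccccc1 | starting material
12 | tetradec-1-ene-1,3,5,7-tetrone (acylketene) | CCCCCCCC(=O)CC(=O)CC(=O)C=C=O | intermediate
13 | benzyl 3,5,7-trioxotetradecanoate | CCCCCCCC(=O)CC(=O)CC(=O)CC(=O)OCc1ccccc1 | intermediate
14 | benzyl 2-heptyl-2-hydroxy-4,6-dioxocyclohexane-1-carboxylate (stereoisomer mixture) | CCCCCCCC1(O)CC(=O)CC(=O)C1C(=O)OCc1ccccc1 | intermediate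
15 | benzyl 2-heptyl-4,6-dihydroxybenzoate | CCCCCCCc1cc(O)cc(O)c1C(=O)OCc1ccccc1 | intermediate
16 | oct-1-ene-1,3,5,7-tetrone (acylketene) | CC(=O)CC(=O)CC(=O)C=C=O | intermediate
17 | benzyl 2-heptyl-6-hydroxy-4-[(3,5,7-trioxooctanoyl)oxy]benzoate | CCCCCCCc1cc(OC(=O)CC(=O)CC(=O)CC(C)=O)cc(O)c1C(=O)OCc1ccccc1 | intermediate
18 | benzyl 2-heptyl-6-hydroxy-4-{[(2-hydroxy-2-methyl-4,6-dioxocyclohexyl)carbonyl]oxy}benzoate (stereoisomer mixture) | CCCCCCCc1cc(OC(=O)C2C(=O)CC(=O)CC2(C)O)cc(O)c1C(=O)OCc1ccccc1 | intermediate
19 | benzyl 4-[(2,4-dihydroxy-6-methylbenzoyl)oxy]-2-heptyl-6-hydroxybenzoate | CCCCCCCc1cc(OC(=O)c2c(C)cc(O)cc2O)cc(O)c1C(=O)OCc1ccccc1 | intermediate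
20 | 4-[(2,4-dihydroxy-6-methylbenzoyl)oxy]-2-heptyl-6-hydroxybenzoic acid | CCCCCCCc1cc(OC(=O)c2c(C)cc(O)cc2O)cc(O)c1C(=O)O | target

## Step count and risk

Total step count: 6. Longest linear sequence: 6 steps (steps 1, 2, 3, 4, 5, 6; compound 7 from step 2 enters both step 3 and step 5).

**Step 5 (key step).**
- Capture of ketene 16 by the electron-poor C4 phenol of 15 may be slower than cyclisation of 16 onto its own C5 enol oxygen. At 110 °C an aryl β-keto ester can also revert to ketene and phenol, so material may drain into a pyranone.
- During the base treatment, closure of 17 at the aryl ester carbon (lactonisation or Claisen closure) or base-induced loss of the aryloxide may compete with the aldol. An aryl ester is a much better acyl donor than the alkyl esters for which the sequence is established.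
- Fallback (sets out from 7, uses 15, returns at 20): ring A is closed first and the ester is made afterwards by conventional acylation. Et3N in CH2Cl2 closes 7 with the dioxinone retained and gives 7-hydroxy-2,2,5-trimethyl-4H-1,3-benzodioxin-4-one F1. Benzylation (BnBr, K2CO3, acetone) gives 7-(benzyloxy)-2,2,5-trimethyl-4H-1,3-benzodioxin-4-one F2. KOH in aqueous DMSO opens the ketal to 4-(benzyloxy)-2-hydroxy-6-methylbenzoic acid F3. F3 and 15 are condensed with trifluoroacetic anhydride in toluene at room temperature, which acylates the unchelated C4 hydroxyl of 15 and gives benzyl 4-{[4-(benzyloxy)-2-hydroxy-6-methylbenzoyl]oxy}-2-heptyl-6-hydroxybenzoate F4. Hydrogenolysis of both benzyl groups under the conditions of step 6 gives 20.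

**Step 3.**
- The third deprotonation may be incomplete, which leads to alkylation at an internal carbon or at oxygen or returns 7. The polyanion may decompose on warming by attack on the dioxinone carbonyl, elimination of the iodide by the excess amide base may consume 8, and proton exchange between product and 9 may lead to a second alkylation.
- Fallback (sets out from 4, returns at 10): the seven-carbon chain is brought in together with the ketone carbon, by acylation instead of alkylation. Octanoyl chloride and MeNH(OMe)·HCl (K2CO3, EtOAc/H2O, 0 °C → rt) give N-methoxy-N-methyloctanamide F5. Dianion 6 of 4, formed as in step 2, is acylated at its terminal carbon by F5 (THF, −78 → −40 °C), and acidic work-up gives 10.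

**Step 2.**
- Proton transfer from the acetyl group of 5 to dianion 6 may compete with addition and return 4; O-acylation and cyclisation of 7 during isolation may also occur.
- Fallback (sets out from 1 and 2, returns at 7): soft enolisation replaces the dianion. Commercial monoallyl malonate, benzotriazole and SOCl2 give allyl 3-(1H-benzotriazol-1-yl)-3-oxopropanoate F6. Dienolate 3, formed as in step 1, is acylated by F6 to give allyl 4-(2,2-dimethyl-4-oxo-4H-1,3-dioxin-6-yl)-3-oxobutanoate F7. MgCl2 and pyridine in CH2Cl2 with 2 C-acylate the doubly activated methylene next to the ester and give allyl 2-acetyl-4-(2,2-dimethyl-4-oxo-4H-1,3-dioxin-6-yl)-3-oxobutanoate F8. Pd(PPh3)4 and morpholine remove the allyl group, and the resulting acid decarboxylates to 7. No strong base meets the diketone at any point.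

**Step 4.**
- Triketo ester 13 may close at the ester carbon (pyranone formation with loss of 11), or the benzyl ester may exchange with the alcoholic co-solvent before the aldol closes.
- Fallback (sets out from 10, returns at 15): ring first, ester second. Et3N in CH2Cl2 closes 10 with the dioxinone retained and gives 5-heptyl-7-hydroxy-2,2-dimethyl-4H-1,3-benzodioxin-4-one F9. KOH in aqueous DMSO, with cold acidification, gives 2-heptyl-4,6-dihydroxybenzoic acid F10. BnBr and KHCO3 in DMF alkylate only the carboxylate and give 15.

**Step 1.**
- Proton exchange between product 4 and unreacted dienolate 3, followed by a second acylation or O-acylation, may cap conversion and waste 1.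
- Fallback (sets out from 1, returns at 4): aldol addition followed by oxidation. 1 is converted (LiN(iPr)2, Me3SiCl, THF, −78 °C) into [(2,2-dimethyl-6-methylidene-6H-1,3-dioxin-4-yl)oxy]trimethylsilane F11. Vinylogous Mukaiyama aldol addition to acetaldehyde (BF3·OEt2, CH2Cl2, −78 °C) gives racemic 6-(2-hydroxypropyl)-2,2-dimethyl-4H-1,3-dioxin-4-one F12. Oxidation with Dess–Martin periodinane gives 4.

## Further compounds

F1 | step 5 | 7-hydroxy-2,2,5-trimethyl-4H-1,3-benzodioxin-4-one | Cc1cc(O)cc2c1C(=O)OC(C)(C)O2
F2 | step 5 | 7-(benzyloxy)-2,2,5-trimethyl-4H-1,3-benzodioxin-4-one | Cc1cc(OCc3ccccc3)cc2c1C(=O)OC(C)(C)O2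
F3 | step 5 | 4-(benzyloxy)-2-hydroxy-6-methylbenzoic acid | Cc1cc(OCc2ccccc2)cc(O)c1C(=O)O
F4 | step 5 | benzyl 4-{[4-(benzyloxy)-2-hydroxy-6-methylbenzoyl]oxy}-2-heptyl-6-hydroxybenzoate | CCCCCCCc1cc(OC(=O)c2c(C)cc(OCc3ccccc3)cc2O)cc(O)c1C(=O)OCc1ccccc1
F5 | step 3 | N-methoxy-N-methyloctanamide | CCCCCCCC(=O)N(C)OC
F6 | step 2 | allyl 3-(1H-benzotriazol-1-yl)-3-oxopropanoate | C=CCOC(=O)CC(=O)n1nnc2ccccc21
F7 | step 2 | allyl 4-(2,2-dimethyl-4-oxo-4H-1,3-dioxin-6-yl)-3-oxobutanoate | C=CCOC(=O)CC(=O)CC1=CC(=O)OC(C)(C)O1
F8 | step 2 | allyl 2-acetyl-4-(2,2-dimethyl-4-oxo-4H-1,3-dioxin-6-yl)-3-oxobutanoate | CC(=O)C(C(=O)OCC=C)C(=O)CC1=CC(=O)OC(C)(C)O1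
F9 | step 4 | 5-heptyl-7-hydroxy-2,2-dimethyl-4H-1,3-benzodioxin-4-one | CCCCCCCc1cc(O)cc2c1C(=O)OC(C)(C)O2
F10 | step 4 | 2-heptyl-4,6-dihydroxybenzoic acid | CCCCCCCc1cc(O)cc(O)c1C(=O)O
F11 | step 1 | [(2,2-dimethyl-6-methylidene-6H-1,3-dioxin-4-yl)oxy]trimethylsilane | C=C1C=C(O[Si](C)(C)C)OC(C)(C)O1
F12 | step 1 | 6-(2-hydroxypropyl)-2,2-dimethyl-4H-1,3-dioxin-4-one (racemic) | CC(O)CC1=CC(=O)OC(C)(C)O1
A1 | alternative 1 | 2,4-dihydroxy-6-methylbenzoic acid (orsellinic acid) | Cc1cc(O)cc(O)c1C(=O)O
A2 | alternative 1 | 2,4-bis(benzyloxy)-6-methylbenzoic acid | Cc1cc(OCc2ccccc2)cc(OCc2ccccc2)c1C(=O)O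
A3 | alternative 1 | benzyl 4-{[2,4-bis(benzyloxy)-6-methylbenzoyl]oxy}-2-heptyl-6-hydroxybenzoate | CCCCCCCc1cc(OC(=O)c2c(C)cc(OCc3ccccc3)cc2OCc2ccccc2)cc(O)c1C(=O)OCc1ccccc1
A4 | alternative 2 | benzyl 4-(but-2-ynoyloxy)-2-heptyl-6-hydroxybenzoate | CC#CC(=O)Oc1cc(O)c(C(=O)OCc2ccccc2)c(CCCCCCC)c1
A5 | alternative 2 | 1-methoxy-1,3-bis(trimethylsilyloxy)buta-1,3-diene (double-bond geometry not specified) | COC(O[Si](C)(C)C)=CC(=C)O[Si](C)(C)C
A6 | alternative 3 | 7-hydroxy-5-methyl-2,2-diphenyl-4H-1,3-benzodioxin-4-one | Cc1cc(O)cc2c1C(=O)OC(c1ccccc1)(c1ccccc1)O2
A7 | alternative 3 | 3-hydroxy-5-methyl-6-(oxomethylidene)cyclohexa-2,4-dien-1-one (quinoketene) | CC1=CC(O)=CC(=O)C1=C=O
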